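The readings were generated by integration with made-up constants; noise was put on by code.

| flask | Jo | Zu | Qi | Ek | Dx | remark | time |
|---|---|---|---|---|---|---|---|
| noon | 0.50 mM | 0.50 mM | 4 equiv | 0.05 mol% | 0.28 µM | run made earlier |  |
| dawn | 0.50 mM | 0.50 mM | 4 equiv | 0.05 mol% | 0.44 µM | run made earlier |  |
| summer | 0.50 mM | 0.50 mM | 4 equiv | 0.075 mol% | 0.20 µM | run made earlier |  |
| flask | 0.50 mM | 0.50 mM | 4.00 equiv | 0.05 mol% | 0.20 µM |  | 4.0 min |

| run | time / min | Gy / % | Kj / % |
|---|---|---|---|
| noon | 0.250 | 16.8 | 10.4 |
| noon | 0.667 | 23.2 | 13.4 |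
| noon | 1.33 | 24.8 | 14.5 |
| noon | 3.00 | 24.7 | 13.7 |
| dawn | 0.250 | 17.2 | 10.4 |
| dawn | 0.667 | 22.6 | 13.3 |
| dawn | 1.33 | 24.5 | 15.2 |
| dawn | 3.00 | 24.0 | 15.0 |
| summer | 0.250 | 17.4 | 10.2 |
| summer | 0.667 | 23.5 | 13.8 |
| summer | 1.33 | 25.6 | 14.7 |
| summer | 3.00 | 24.6 | 14.2 |

(scatter of a reading: 0.5 percentage points)

- Qi is single-handed; Jo and Zu are mirror images of each other, charged as a racemate, each of them at the stated concentration
- what was read earlier has a scatter of 0.5 percentage points, one standard deviation
- an excess is the difference of the two amounts in percent of their sum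
- an excess is below zero if the other one leads
- the handed part of Qi does not stay in what it makes, so the products of the two hands are mirror images too

- Gy and Kj together, in percent of the Jo and Zu charged together, at 4.0 min
- excess of Gy over Kj in the product at 4.0 min
- whether the exchange between Jo and Zu keeps pace with the reaction: how far the product's excess at 4.0 min gets from its value without exchange to its value with instant exchange (above 80% keeps pace, below 20% hardly takes part, else lags behind)

A rate in per minute was what I could not read from these runs, so I divided one rate by another. Both hands meet the same Qi, so with no exchange between Jo and Zu the falling Qi cancels, however it is spent, and the logarithm of the fraction of Jo left over that of Zu left stays constant, just as time drops out of a copolymer composition equation. From 1.33 min on, the pooled readings stood near Gy 24.7% and Kj 14.5%, which gave 1.98 for this ratio s, the selectivity factor.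

That was one extreme, in which the excess falls as the yield rises. In the other, instant exchange, Jo equals Zu throughout, Gy over Kj is s itself, and the excess is s less one over s plus one at any yield. Read that way, the same plateau gave s of 1.70, so its excess of 25.9% fitted either extreme with its own s. I took the first s, a choice the readings did not force. Instant exchange then stood at 32.9%, and I expected this flask near 39.2% and 25.9%, at the no-exchange end.

The forecast gave 39%, 26.8% and "lags behind", calling the flask “roughly halfway”; on the pace I differed from it.

The flask gave 39.3% and 25.0%, and the exchange hardly takes part, getting 4.5% of the way; with the exchange struck out, the excess was 24.7%. Put to use on the flask's Kj of 14.7%, my s, read from scattered readings, reckoned Gy 25.0% and an excess of 25.8%, which is 0.8 percentage points above the excess the flask gave.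

    Qi + Zu → Kj (k = 12.0 M⁻¹ s⁻¹)
    Ek ⇌ Ja (K = 7.00, k = 0.00600 s⁻¹)
    Qi → Qe (k = 0.0550 s⁻¹)
    Ja + Dx ⇌ Jy, settled at all times (K = 3.80 × 10⁶ M⁻¹)
    Jo + Ja ⇌ Zu + Ja, rate k5*[Ja]*[Jo] forward; the back reaction follows from the equilibrium constant (k = 1.00 × 10⁵ M⁻¹ s⁻¹)
    Qi + Jo → Gy (k = 23.0 M⁻¹ s⁻¹)

For the neighbour with 10.0 equiv of Qi, Kj at 30.2% with s gave Gy 42.0% and an excess of 16.3%. The computed neighbour gave 42.0% and 16.4%.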